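**Retrosynthetic overview**

1. Target 21 comes from fluoride desilylation of bis-silyl ether 20. Compound 20 is cut at C10–C11 into the ring A diyne 9 (C13), one CH3 from AlMe3, and the C26 hexaenyl iodide 18 (fragment 2).
2. Enabling feature: the C7≡C8 triple bond sits directly on C9 of the trisubstituted C9(CH3)=C10H alkene next to ring A. This enyne is the syn-methylmetalation product of a terminal buta-1,3-diynyl group, so the C9–CH3 bond, the C9=C10 geometry and the C10–C11 bond arise in one operation.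
3. Iodide 18 is cut at C10'–C11' into the ring B alkyne 13, CH3 (AlMe3) and the C12 diiodide 16, which comes from twofold Takai olefination of the C10 dialdehyde 14.
4. Diyne 9 and alkyne 13 both come from one enol triflate 4 (sp–sp2 and sp3–sp2 Negishi couplings), made from (4R,6R)-actinol 1, whose C4 becomes C3 and C3'.
5. No ring is formed in the route: ring A and ring B are both carried over from 1. Ring B is elaborated first (steps 5, 6, 8) and ring A is joined last (step 9).

Key step: step 9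

Assumption: compounds 1, 5, 10 and all-E 14 are taken as purchasable, and all polyene steps (7 to 10) are run under argon with exclusion of light.

**Step 1**
Reactants: 1 (4R,6R)-4-hydroxy-2,2,6-trimethylcyclohexan-1-one
Product: 2 (4R,6R)-4-{[tert-butyl(dimethyl)silyl]oxy}-2,2,6-trimethylcyclohexan-1-one
Conditions: TBSCl, imidazole, DMF, 23 °C
Reagents that add atoms: tert-butyldimethylsilyl chloride, CC(C)(C)[Si](C)(C)Cl
Why: Standard silylation of a secondary alcohol with a silyl chloride and imidazole should protect the hydroxyl without touching either stereocentre.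

**Step 2**
Reactants: 2 (4R,6R)-4-{[tert-butyl(dimethyl)silyl]oxy}-2,2,6-trimethylcyclohexan-1-one
Product: 4 (4R)-4-{[tert-butyl(dimethyl)silyl]oxy}-2,6,6-trimethylcyclohex-1-en-1-yl trifluoromethanesulfonate, via lithium enolate 3 (not isolated)
Conditions: LiN(i-Pr)2, THF, −78 °C; then PhNTf2, −78→23 °C; aq NH4Cl
Reagents that add atoms: N-phenylbis(trifluoromethanesulfonimide), O=S(=O)(N(c1ccccc1)S(=O)(=O)C(F)(F)F)C(F)(F)F; lithium diisopropylamide (supplies the Li of 3 only), [Li]N(C(C)C)C(C)C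
Why: Enolate O-triflation should give a single enol triflate because the ketone can enolise only towards C6 (C2 is quaternary), which erases the C6 stereocentre on purpose and leaves C4 untouched.

**Step 3**
Reactants: 4 (4R)-4-{[tert-butyl(dimethyl)silyl]oxy}-2,6,6-trimethylcyclohex-1-en-1-yl trifluoromethanesulfonate; 5 1,4-bis(trimethylsilyl)buta-1,3-diyne
Product: 8 tert-butyl(dimethyl)({(1R)-3,5,5-trimethyl-4-[4-(trimethylsilyl)buta-1,3-diyn-1-yl]cyclohex-3-en-1-yl}oxy)silane, via lithium diynide 6 (not isolated), via diynylzinc chloride 7 (not isolated)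
Conditions: 5, MeLi·LiBr, THF, 23 °C; ZnCl2, 0 °C; then 4, Pd(PPh3)4 (5 mol %), THF, 23→50 °C
Reagents that add atoms: methyllithium (supplies the Li of 6 only), [Li]C; zinc dichloride (supplies the ZnCl of 7 only), Cl[Zn]Cl
Why: Mono-desilylation of the bis-silyl diyne by MeLi, transmetalation to zinc and Negishi alkynyl–alkenyl coupling should proceed because zerovalent palladium inserts readily into the C–OTf bond and sp–sp2 reductive elimination is fast even at a tetrasubstituted alkene.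

**Step 4**
Reactants: 8 tert-butyl(dimethyl)({(1R)-3,5,5-trimethyl-4-[4-(trimethylsilyl)buta-1,3-diyn-1-yl]cyclohex-3-en-1-yl}oxy)silane
Product: 9 {[(1R)-4-(buta-1,3-diyn-1-yl)-3,5,5-trimethylcyclohex-3-en-1-yl]oxy}(tert-butyl)dimethylsilane
Conditions: K2CO3 (0.2 equiv), MeOH/THF, 0 °C; kept and used at once as a solution
Reagents that add atoms: none
Why: Methanolysis of the alkynyl C–Si bond (protodesilylation) should be fast and selective, since the secondary silyl ether is inert to methanolic carbonate.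

**Step 5**
Reactants: 4 (4R)-4-{[tert-butyl(dimethyl)silyl]oxy}-2,6,6-trimethylcyclohex-1-en-1-yl trifluoromethanesulfonate; 10 (4-bromobut-1-yn-1-yl)trimethylsilane
Product: 12 tert-butyl(dimethyl)({(1R)-3,5,5-trimethyl-4-[4-(trimethylsilyl)but-3-yn-1-yl]cyclohex-3-en-1-yl}oxy)silane, via alkylzinc bromide 11 (not isolated)
Conditions: 10, Zn dust, I2 (5 mol %), DMA, 70 °C; then 4, Pd(dppf)Cl2 (5 mol %), DMA/THF, 60 °C
Reagents that add atoms: zinc metal (supplies the Zn of 11 only), [Zn]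
Why: Zinc insertion into the primary bromide followed by Negishi alkyl–alkenyl coupling should form the C6'–C7' bond, the wide-bite-angle dppf ligand favouring reductive elimination over β-hydride elimination of the homopropargylic zinc reagent.

**Step 6**
Reactants: 12 tert-butyl(dimethyl)({(1R)-3,5,5-trimethyl-4-[4-(trimethylsilyl)but-3-yn-1-yl]cyclohex-3-en-1-yl}oxy)silane
Product: 13 {[(1R)-4-(but-3-yn-1-yl)-3,5,5-trimethylcyclohex-3-en-1-yl]oxy}(tert-butyl)dimethylsilane
Conditions: K2CO3 (0.2 equiv), MeOH/THF, 23 °C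
Reagents that add atoms: none
Why: The same protodesilylation of an alkynylsilane should free the terminal alkyne while the silyl ether survives.

**Step 7**
Reactants: 14 (2E,4E,6E)-2,7-dimethylocta-2,4,6-trienedial
Product: 16 (1E,3E,5E,7E,9E)-1,10-diiodo-3,8-dimethyldeca-1,3,5,7,9-pentaene, via iodotetraenal 15 (not isolated)
Conditions: CHI3 (5 equiv), CrCl2 (16 equiv), THF/1,4-dioxane, 0→23 °C, dark
Reagents that add atoms: iodoform, IC(I)I
Why: Twofold Takai iodo-olefination with the gem-dichromium reagent formed from CHI3 and divalent chromium should convert both enal carbonyls into E-iodoalkenes through anti elimination of the β-oxido dichromium adducts, without disturbing the existing triene.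

**Step 8**
Reactants: 13 {[(1R)-4-(but-3-yn-1-yl)-3,5,5-trimethylcyclohex-3-en-1-yl]oxy}(tert-butyl)dimethylsilane; 16 (1E,3E,5E,7E,9E)-1,10-diiodo-3,8-dimethyldeca-1,3,5,7,9-pentaene
Product: 18 tert-butyl({(1R)-4-[(3E,5E,7E,9E,11E,13E)-14-iodo-3,7,12-trimethyltetradeca-3,5,7,9,11,13-hexaen-1-yl]-3,5,5-trimethylcyclohex-3-en-1-yl}oxy)dimethylsilane, via alkenylalane 17 (not isolated)
Conditions: AlMe3 (2 equiv), Cp2ZrCl2 (0.25 equiv), CH2Cl2, 0→23 °C; volatiles removed in vacuo; then 16 (3 equiv), ZnCl2 (0.5 equiv, co-catalyst), Pd2(dba)3 (2.5 mol %), P(2-furyl)3 (10 mol %), THF, 23 °C, dark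
Reagents that add atoms: trimethylaluminium, C[Al](C)C
Why: Zr-catalysed syn-methylalumination of the terminal alkyne followed by Pd/Zn-catalysed Negishi alkenyl–alkenyl coupling should set the C9'=C10' E geometry and form C10'–C11' with retention, the excess of diiodide 16 (recoverable) favouring mono-coupling.

**Step 9**
Reactants: 9 {[(1R)-4-(buta-1,3-diyn-1-yl)-3,5,5-trimethylcyclohex-3-en-1-yl]oxy}(tert-butyl)dimethylsilane; 18 tert-butyl({(1R)-4-[(3E,5E,7E,9E,11E,13E)-14-iodo-3,7,12-trimethyltetradeca-3,5,7,9,11,13-hexaen-1-yl]-3,5,5-trimethylcyclohex-3-en-1-yl}oxy)dimethylsilane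
Product: 20 (all-E,3R,3'R)-3,3'-bis{[tert-butyl(dimethyl)silyl]oxy}-7,8-didehydro-7',8'-dihydro-β,β-carotene, via dienynylalane 19 (not isolated)
Conditions: AlMe3 (2 equiv), Cp2ZrCl2 (0.25 equiv), CH2Cl2, −20→0 °C; volatiles removed in vacuo at 0 °C; then 18 (0.7 equiv), ZnCl2 (0.5 equiv, co-catalyst), Pd2(dba)3 (2.5 mol %), P(2-furyl)3 (10 mol %), THF, 23 °C, dark
Reagents that add atoms: trimethylaluminium, C[Al](C)C
Why: Zr-catalysed methylalumination adds CH3–Al syn across the terminal C9≡C10 bond of 9 (CH3 to C9, Al to C10), and the resulting alane 19 is passed via zinc to the alkenylpalladium iodide formed by oxidative addition of zerovalent palladium into the C11–I bond of 18, reductive elimination then forming C10–C11 with retention at both alkenes. The closest known reaction type is the one-flask carboalumination/Pd–Zn alkenyl–alkenyl cross-coupling used for conjugated polyenes, applied here to a terminal 1,3-diyne. No ring is closed and no stereocentre is created; the only new stereo-element is the C9=C10 double bond, whose E geometry (C8 trans to C11) is fixed kinetically by the syn addition, which matters because 9Z isomers of 7,8-didehydro polyenes are thermodynamically competitive and equilibration must be avoided. The step needs regioselectivity (Al at terminal C10), chemoselectivity for C9≡C10 over C7≡C8 and no CH3 transfer to the iodide: the first follows from the terminal alkyne, the second from shielding of C7≡C8 by the fully substituted C6 flanked by the C1 gem-dimethyl and C5 methyl groups, and the third from evaporating excess AlMe3 before 18 is added. Both silyl ethers at C3 and C3' are inert to the alane and to the mild coupling conditions.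

**Step 10**
Reactants: 20 (all-E,3R,3'R)-3,3'-bis{[tert-butyl(dimethyl)silyl]oxy}-7,8-didehydro-7',8'-dihydro-β,β-carotene
Product: 21 (all-E,3R,3'R)-7,8-didehydro-7',8'-dihydro-β,β-carotene-3,3'-diol
Conditions: Bu4NF, THF, 23 °C, dark
Reagents that add atoms: none
Why: Fluoride-mediated cleavage of the two secondary silyl ethers should liberate the diol under non-acidic conditions that leave the polyene geometry and both stereocentres untouched.

**Compound list**

1 | (4R,6R)-4-hydroxy-2,2,6-trimethylcyclohexan-1-one (actinol) | O=C1C(C)(C)C[C@H](O)C[C@H]1C | starting material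
2 | (4R,6R)-4-{[tert-butyl(dimethyl)silyl]oxy}-2,2,6-trimethylcyclohexan-1-one | O=C1C(C)(C)C[C@H](O[Si](C)(C)C(C)(C)C)C[C@H]1C | intermediate
3 | lithium (4R)-4-{[tert-butyl(dimethyl)silyl]oxy}-2,6,6-trimethylcyclohex-1-en-1-olate | [Li]OC1=C(C)C[C@@H](O[Si](C)(C)C(C)(C)C)CC1(C)C | intermediate (not isolated)
4 | (4R)-4-{[tert-butyl(dimethyl)silyl]oxy}-2,6,6-trimethylcyclohex-1-en-1-yl trifluoromethanesulfonate | CC1=C(OS(=O)(=O)C(F)(F)F)C(C)(C)C[C@H](O[Si](C)(C)C(C)(C)C)C1 | intermediate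
5 | 1,4-bis(trimethylsilyl)buta-1,3-diyne | C[Si](C)(C)C#CC#C[Si](C)(C)C | starting material
6 | [4-(trimethylsilyl)buta-1,3-diyn-1-yl]lithium | [Li]C#CC#C[Si](C)(C)C | intermediate (not isolated)
7 | chloro[4-(trimethylsilyl)buta-1,3-diyn-1-yl]zinc | Cl[Zn]C#CC#C[Si](C)(C)C | intermediate (not isolated)
8 | tert-butyl(dimethyl)({(1R)-3,5,5-trimethyl-4-[4-(trimethylsilyl)buta-1,3-diyn-1-yl]cyclohex-3-en-1-yl}oxy)silane | CC1=C(C#CC#C[Si](C)(C)C)C(C)(C)C[C@H](O[Si](C)(C)C(C)(C)C)C1 | intermediate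
9 | {[(1R)-4-(buta-1,3-diyn-1-yl)-3,5,5-trimethylcyclohex-3-en-1-yl]oxy}(tert-butyl)dimethylsilane | CC1=C(C#CC#C)C(C)(C)C[C@H](O[Si](C)(C)C(C)(C)C)C1 | intermediate
10 | (4-bromobut-1-yn-1-yl)trimethylsilane | C[Si](C)(C)C#CCCBr | starting material
11 | bromo[4-(trimethylsilyl)but-3-yn-1-yl]zinc | C[Si](C)(C)C#CCC[Zn]Br | intermediate (not isolated)
12 | tert-butyl(dimethyl)({(1R)-3,5,5-trimethyl-4-[4-(trimethylsilyl)but-3-yn-1-yl]cyclohex-3-en-1-yl}oxy)silane | CC1=C(CCC#C[Si](C)(C)C)C(C)(C)C[C@H](O[Si](C)(C)C(C)(C)C)C1 | intermediate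
13 | {[(1R)-4-(but-3-yn-1-yl)-3,5,5-trimethylcyclohex-3-en-1-yl]oxy}(tert-butyl)dimethylsilane | CC1=C(CCC#C)C(C)(C)C[C@H](O[Si](C)(C)C(C)(C)C)C1 | intermediate
14 | (2E,4E,6E)-2,7-dimethylocta-2,4,6-trienedial | O=C/C(C)=C/C=C/C=C(C)/C=O | starting material
15 | (2E,4E,6E,8E)-9-iodo-2,7-dimethylnona-2,4,6,8-tetraenal | O=C/C(C)=C/C=C/C=C(C)/C=C/I | intermediate (not isolated)
16 | (1E,3E,5E,7E,9E)-1,10-diiodo-3,8-dimethyldeca-1,3,5,7,9-pentaene | I/C=C/C(C)=C/C=C/C=C(C)/C=C/I | intermediate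
17 | [(1E)-4-[(4R)-4-{[tert-butyl(dimethyl)silyl]oxy}-2,6,6-trimethylcyclohex-1-en-1-yl]-2-methylbut-1-en-1-yl](dimethyl)alane | C[Al](C)/C=C(\C)CCC1=C(C)C[C@@H](O[Si](C)(C)C(C)(C)C)CC1(C)C | intermediate (not isolated)
18 | tert-butyl({(1R)-4-[(3E,5E,7E,9E,11E,13E)-14-iodo-3,7,12-trimethyltetradeca-3,5,7,9,11,13-hexaen-1-yl]-3,5,5-trimethylcyclohex-3-en-1-yl}oxy)dimethylsilane (fragment 2) | I/C=C/C(C)=C/C=C/C=C(C)/C=C/C=C(\C)CCC1=C(C)C[C@@H](O[Si](C)(C)C(C)(C)C)CC1(C)C | intermediate
19 | [(1E)-4-[(4R)-4-{[tert-butyl(dimethyl)silyl]oxy}-2,6,6-trimethylcyclohex-1-en-1-yl]-2-methylbut-1-en-3-yn-1-yl](dimethyl)alane | CC1=C(C#C/C(C)=C/[Al](C)C)C(C)(C)C[C@H](O[Si](C)(C)C(C)(C)C)C1 | intermediate (not isolated)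
20 | (all-E,3R,3'R)-3,3'-bis{[tert-butyl(dimethyl)silyl]oxy}-7,8-didehydro-7',8'-dihydro-β,β-carotene | CC1=C(C#C/C(C)=C/C=C/C(C)=C/C=C/C=C(C)/C=C/C=C(\C)CCC2=C(C)C[C@@H](O[Si](C)(C)C(C)(C)C)CC2(C)C)C(C)(C)C[C@H](O[Si](C)(C)C(C)(C)C)C1 | intermediate
21 | (all-E,3R,3'R)-7,8-didehydro-7',8'-dihydro-β,β-carotene-3,3'-diol | CC1=C(C#C/C(C)=C/C=C/C(C)=C/C=C/C=C(C)/C=C/C=C(\C)CCC2=C(C)C[C@@H](O)CC2(C)C)C(C)(C)C[C@H](O)C1 | target

**Step count and risks**

Total step count: 10. Longest linear sequence: 7 steps (steps 1, 2, 5, 6, 8, 9, 10).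

Steps most likely to fail:

1. Step 9. The acidic terminal C–H of the diyne may be aluminated instead of carbometalated, or regio-isomeric alane may be carried into the coupling, so that alkynyl-linked or wrongly methylated material is joined to 18. The fallback sets out from 9 and returns at 20, and separates the carbometalation from the union. The alane 19 is quenched with I2 (THF, −30 °C) to give tert-butyl({(1R)-4-[(3E)-4-iodo-3-methylbut-3-en-1-yn-1-yl]-3,5,5-trimethylcyclohex-3-en-1-yl}oxy)dimethylsilane F1, which can be purified. Miyaura borylation (B2pin2, Pd(dppf)Cl2, KOPh, toluene, 50 °C) converts it into tert-butyl(dimethyl)({(1R)-3,5,5-trimethyl-4-[(3E)-3-methyl-4-(4,4,5,5-tetramethyl-1,3,2-dioxaborolan-2-yl)but-3-en-1-yn-1-yl]cyclohex-3-en-1-yl}oxy)silane F2. Suzuki–Miyaura coupling of this boronate with 18 (Pd(PPh3)4, K3PO4, THF/H2O, 23 °C) should then give 20.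

2. Step 8. Over-coupling at both C–I termini of the diiodide and poor chromatographic separation of the three non-polar polyenes may erode the supply of 18. The fallback sets out from 13 and returns at 18, and replaces the statistical mono-coupling by a polarity-differentiated olefination sequence.
   - The alane 17 is turned into its ate complex with n-BuLi and trapped with paraformaldehyde to give (2E)-5-[(4R)-4-{[tert-butyl(dimethyl)silyl]oxy}-2,6,6-trimethylcyclohex-1-en-1-yl]-3-methylpent-2-en-1-ol F3.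
   - Appel bromination (CBr4, PPh3, CH2Cl2, 0 °C) gives {[(1R)-4-[(3E)-5-bromo-3-methylpent-3-en-1-yl]-3,5,5-trimethylcyclohex-3-en-1-yl]oxy}(tert-butyl)dimethylsilane F4.
   - Arbuzov reaction with P(OEt)3 (110 °C) gives diethyl {(2E)-5-[(4R)-4-{[tert-butyl(dimethyl)silyl]oxy}-2,6,6-trimethylcyclohex-1-en-1-yl]-3-methylpent-2-en-1-yl}phosphonate F5.
   - Horner–Wadsworth–Emmons reaction with excess 14 (NaN(SiMe3)2, THF, −78→0 °C) gives (2E,4E,6E,8E,10E)-13-[(4R)-4-{[tert-butyl(dimethyl)silyl]oxy}-2,6,6-trimethylcyclohex-1-en-1-yl]-2,7,11-trimethyltrideca-2,4,6,8,10-pentaenal F6, which is easily separated from 14 by polarity.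
   - Takai olefination of this aldehyde (CHI3, CrCl2, THF/1,4-dioxane) should give 18.

3. Step 5. Slow transmetalation and reductive elimination at the hindered tetrasubstituted alkenylpalladium centre may let β-hydride elimination and reduction of the triflate take over. The fallback sets out from 4 and returns at 13, and makes the C6'–C7' bond as an sp–sp2 bond before saturating it.
   - Sonogashira coupling of 4 with prop-2-yn-1-ol (Pd(PPh3)4, CuI, i-Pr2NH, DMF, 23 °C) gives 3-[(4R)-4-{[tert-butyl(dimethyl)silyl]oxy}-2,6,6-trimethylcyclohex-1-en-1-yl]prop-2-yn-1-ol F7.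
   - Hydrogenation (H2, Pd/C, EtOAc) should saturate the triple bond but not the tetrasubstituted ring alkene, giving 3-[(4R)-4-{[tert-butyl(dimethyl)silyl]oxy}-2,6,6-trimethylcyclohex-1-en-1-yl]propan-1-ol F8.
   - Dess–Martin oxidation gives 3-[(4R)-4-{[tert-butyl(dimethyl)silyl]oxy}-2,6,6-trimethylcyclohex-1-en-1-yl]propanal F9.
   - Seyferth–Gilbert homologation with dimethyl (1-diazo-2-oxopropyl)phosphonate (K2CO3, MeOH) should give 13.

**Further compounds**

F1 | step 9 | tert-butyl({(1R)-4-[(3E)-4-iodo-3-methylbut-3-en-1-yn-1-yl]-3,5,5-trimethylcyclohex-3-en-1-yl}oxy)dimethylsilane | CC1=C(C#C/C(C)=C/I)C(C)(C)C[C@H](O[Si](C)(C)C(C)(C)C)C1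
F2 | step 9 | tert-butyl(dimethyl)({(1R)-3,5,5-trimethyl-4-[(3E)-3-methyl-4-(4,4,5,5-tetramethyl-1,3,2-dioxaborolan-2-yl)but-3-en-1-yn-1-yl]cyclohex-3-en-1-yl}oxy)silane | CC1=C(C#C/C(C)=C/B2OC(C)(C)C(C)(C)O2)C(C)(C)C[C@H](O[Si](C)(C)C(C)(C)C)C1
F3 | step 8 | (2E)-5-[(4R)-4-{[tert-butyl(dimethyl)silyl]oxy}-2,6,6-trimethylcyclohex-1-en-1-yl]-3-methylpent-2-en-1-ol | OC/C=C(\C)CCC1=C(C)C[C@@H](O[Si](C)(C)C(C)(C)C)CC1(C)C
F4 | step 8 | {[(1R)-4-[(3E)-5-bromo-3-methylpent-3-en-1-yl]-3,5,5-trimethylcyclohex-3-en-1-yl]oxy}(tert-butyl)dimethylsilane | BrC/C=C(\C)CCC1=C(C)C[C@@H](O[Si](C)(C)C(C)(C)C)CC1(C)C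
F5 | step 8 | diethyl {(2E)-5-[(4R)-4-{[tert-butyl(dimethyl)silyl]oxy}-2,6,6-trimethylcyclohex-1-en-1-yl]-3-methylpent-2-en-1-yl}phosphonate | CCOP(=O)(OCC)C/C=C(\C)CCC1=C(C)C[C@@H](O[Si](C)(C)C(C)(C)C)CC1(C)C
F6 | step 8 | (2E,4E,6E,8E,10E)-13-[(4R)-4-{[tert-butyl(dimethyl)silyl]oxy}-2,6,6-trimethylcyclohex-1-en-1-yl]-2,7,11-trimethyltrideca-2,4,6,8,10-pentaenal | O=C/C(C)=C/C=C/C=C(C)/C=C/C=C(\C)CCC1=C(C)C[C@@H](O[Si](C)(C)C(C)(C)C)CC1(C)C
F7 | step 5 | 3-[(4R)-4-{[tert-butyl(dimethyl)silyl]oxy}-2,6,6-trimethylcyclohex-1-en-1-yl]prop-2-yn-1-ol | CC1=C(C#CCO)C(C)(C)C[C@H](O[Si](C)(C)C(C)(C)C)C1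
F8 | step 5 | 3-[(4R)-4-{[tert-butyl(dimethyl)silyl]oxy}-2,6,6-trimethylcyclohex-1-en-1-yl]propan-1-ol | CC1=C(CCCO)C(C)(C)C[C@H](O[Si](C)(C)C(C)(C)C)C1
F9 | step 5 | 3-[(4R)-4-{[tert-butyl(dimethyl)silyl]oxy}-2,6,6-trimethylcyclohex-1-en-1-yl]propanal | CC1=C(CCC=O)C(C)(C)C[C@H](O[Si](C)(C)C(C)(C)C)C1
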